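Ring B is closed by a formal [3+3] annulation that joins C1 to C2 and C10 to C4 in one flask. The precursors are the 1,3-bis(trifluoroborate) 5, with an aryl boron on C10 and a configured benzylic boron on C1, and the fully elaborated (E)-enal 18 (C2–C4 plus the side chain). One rhodium–diene catalyst first adds C10 to the β-carbon C4 under ligand control, then adds C1, with retention, to the freed aldehyde C2. The step exploits that C1 and C10, both bonded to C9 of aromatic ring A, form a benzylic/aryl 1,3-dinucleophile that matches the 1,3-dielectrophile C2/C4. The C2 carbinol is then deoxygenated and C6 is carboxylated by ortho-lithiation.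

Key step: step 12

Remark on numbering: C1 is the ring-B CH bearing the methyl group, C2 and C3 are the ring CH2 groups, C4 is the ring CH bearing the side chain, C5 is the aromatic CH, C6 bears the carboxyl group, C7 and C8 bear the hydroxyl groups, C9 is the aromatic carbon bonded to C1 and C10 the one bonded to C4; C11 is the side-chain CH with its hydroxymethyl carbon C18, C12–C14 are the chain CH2 groups, and C15 is the CH with hydroxymethyl C16.

Remark on the chemistry: the ligand antipodes named are those expected to give the stated configurations; if the sense of induction on these substrates proves opposite, the antipodal ligand is used.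

Step 1
Reactants: 1 6-bromo-2,3-dimethoxybenzaldehyde
Product: 2 1-bromo-2-ethenyl-3,4-dimethoxybenzene
Conditions: Ph3PCH3Br, KOtBu, THF, 0 °C to rt
Reagents that add atoms: methyltriphenylphosphonium bromide C[P+](c1ccccc1)(c1ccccc1)c1ccccc1.[Br-]
Why: Wittig methylenation with the non-stabilised ylide should convert the hindered aryl aldehyde cleanly into the vinylarene and creates no stereocentre.

Step 2
Reactants: 2 1-bromo-2-ethenyl-3,4-dimethoxybenzene
Product: 3 2-[(1S)-1-(6-bromo-2,3-dimethoxyphenyl)ethyl]-4,4,5,5-tetramethyl-1,3,2-dioxaborolane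
Conditions: CuCl (3 mol %), (R)-DTBM-SEGPHOS (3.3 mol %), NaOtBu (6 mol %), HBpin, toluene, rt
Reagents that add atoms: pinacolborane B1OC(C)(C)C(C)(C)O1
Why: Copper hydride-catalysed Markovnikov hydroboration should place copper on the benzylic carbon and exchange it for boron by σ-bond metathesis with HBpin, the chiral bisphosphine setting the (S) centre at C1 in the hydrocupration while the aryl bromide stays untouched.

Step 3
Reactants: 3 2-[(1S)-1-(6-bromo-2,3-dimethoxyphenyl)ethyl]-4,4,5,5-tetramethyl-1,3,2-dioxaborolane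
Product: 4 2-{3,4-dimethoxy-2-[(1S)-1-(4,4,5,5-tetramethyl-1,3,2-dioxaborolan-2-yl)ethyl]phenyl}-4,4,5,5-tetramethyl-1,3,2-dioxaborolane
Conditions: Pd(dppf)Cl2 (5 mol %), B2pin2, KOAc, 1,4-dioxane, 90 °C
Reagents that add atoms: bis(pinacolato)diboron CC1(C)OB(OC1(C)C)B1OC(C)(C)C(C)(C)O1
Why: Miyaura borylation should replace the aryl bromide at C10 by boron, and the secondary sp3 boronate does not transmetalate under the acetate conditions, so the C1 centre is preserved.

Step 4
Reactants: 4 2-{3,4-dimethoxy-2-[(1S)-1-(4,4,5,5-tetramethyl-1,3,2-dioxaborolan-2-yl)ethyl]phenyl}-4,4,5,5-tetramethyl-1,3,2-dioxaborolane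
Product: 5 dipotassium trifluoro{(1S)-1-[2,3-dimethoxy-6-(trifluoroboranuidyl)phenyl]ethyl}boranuide
Conditions: KHF2, MeOH/H2O, rt
Reagents that add atoms: potassium hydrogen difluoride F.[F-].[K+]
Why: Fluoride exchange should convert both pinacol boronates into trifluoroborates, the boron form needed for rhodium-catalysed transfer of a secondary benzylic group, without touching the C1 centre.

Step 5
Reactants: 6 (2R)-3-bromo-2-methylpropan-1-ol
Product: 7 tert-butyl{[(2R)-3-bromo-2-methylpropyl]oxy}dimethylsilane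
Conditions: TBSCl, imidazole, CH2Cl2, 0 °C to rt
Reagents that add atoms: tert-butyl(chloro)dimethylsilane CC(C)(C)[Si](C)(C)Cl
Why: Silylation of the primary alcohol protects the future C16 hydroxyl, and the C15 centre comes unchanged from the commercial building block.

Step 6
Reactants: 7 tert-butyl{[(2R)-3-bromo-2-methylpropyl]oxy}dimethylsilane, 8 oxirane
Product: 10 (4S)-5-{[tert-butyl(dimethyl)silyl]oxy}-4-methylpentan-1-ol, via Grignard reagent 9 (not isolated)
Conditions: Mg, THF, 40 °C; then CuI (10 mol %), oxirane, −30 to 0 °C; aq NH4Cl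
Reagents that add atoms: none
Why: The Grignard reagent should open oxirane under CuI catalysis in an SN2 reaction that adds C13 and C12 and leaves the C15 centre untouched.

Step 7
Reactants: 10 (4S)-5-{[tert-butyl(dimethyl)silyl]oxy}-4-methylpentan-1-ol
Product: 11 tert-butyl{[(2S)-5-bromo-2-methylpentyl]oxy}dimethylsilane
Conditions: CBr4, PPh3, CH2Cl2, 0 °C
Reagents that add atoms: tetrabromomethane BrC(Br)(Br)Br
Why: Appel bromination should convert the primary alcohol into the bromide under neutral conditions that spare the silyl ether.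

Step 8
Reactants: 12 methyl (2E)-4-bromobut-2-enoate
Product: 13 (2E)-4-bromobut-2-en-1-ol
Conditions: i-Bu2AlH, CH2Cl2, −78 °C
Reagents that add atoms: none
Why: At low temperature the aluminium hydride should reduce the conjugated ester 1,2 to the allylic alcohol with retention of the (E) geometry and of the allylic bromide.

Step 9
Reactants: 13 (2E)-4-bromobut-2-en-1-ol
Product: 14 tert-butyl{[(2E)-4-bromobut-2-en-1-yl]oxy}dimethylsilane
Conditions: TBSCl, imidazole, CH2Cl2, 0 °C
Reagents that add atoms: tert-butyl(chloro)dimethylsilane CC(C)(C)[Si](C)(C)Cl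
Why: Silylation protects the future C18 hydroxyl and gives the allylic bromide needed for the allylic alkylation.

Step 10
Reactants: 11 tert-butyl{[(2S)-5-bromo-2-methylpentyl]oxy}dimethylsilane, 14 tert-butyl{[(2E)-4-bromobut-2-en-1-yl]oxy}dimethylsilane
Product: 16 (2S,6S)-2-ethenyl-6-methylheptane-1,7-diol bis(tert-butyldimethylsilyl) ether, via Grignard reagent 15 (not isolated)
Conditions: Mg, Et2O, rt; then CuBr·SMe2 (3 mol %), (R,Rp)-Taniaphos (3.5 mol %), 14, CH2Cl2, −75 °C
Reagents that add atoms: none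
Why: Copper-catalysed asymmetric allylic alkylation should deliver the alkyl group to the γ-carbon of the allylic bromide (SN2′, branched product), the chiral ferrocenyl diphosphine controlling the face and so setting the (S) centre at C11.

Step 11
Reactants: 16 (2S,6S)-2-ethenyl-6-methylheptane-1,7-diol bis(tert-butyldimethylsilyl) ether, 17 (2E)-but-2-enal
Product: 18 (2E,4S,8S)-9-{[tert-butyl(dimethyl)silyl]oxy}-4-({[tert-butyl(dimethyl)silyl]oxy}methyl)-8-methylnon-2-enal
Conditions: (2E)-but-2-enal (excess), second-generation Hoveyda–Grubbs catalyst (5 mol %), CH2Cl2, 40 °C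
Reagents that add atoms: none
Why: Cross-metathesis of the terminal alkene with the electron-poor enal partner should give the (E)-enal selectively under neutral conditions that do not epimerise the γ-centre C11.

Step 12
Reactants: 5 dipotassium trifluoro{(1S)-1-[2,3-dimethoxy-6-(trifluoroboranuidyl)phenyl]ethyl}boranuide, 18 (2E,4S,8S)-9-{[tert-butyl(dimethyl)silyl]oxy}-4-({[tert-butyl(dimethyl)silyl]oxy}methyl)-8-methylnon-2-enal
Product: 20 (1S,4S)-4-[(2S,6S)-1,7-bis{[tert-butyl(dimethyl)silyl]oxy}-6-methylheptan-2-yl]-7,8-dimethoxy-1-methyl-1,2,3,4-tetrahydronaphthalen-2-ol (both C2 epimers), via trifluoroborate aldehyde 19 (not isolated)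
Conditions: [RhCl(C2H4)2]2 (2.5 mol %), (S,S)-Ph-bod* [(1S,4S)-2,5-diphenylbicyclo[2.2.2]octa-2,5-diene] (5.5 mol %), K2CO3, 1,4-dioxane/H2O (10:1), 40 °C; then 80 °C
Reagents that add atoms: none
Why: Proposed new method: the aryl group of 5 is transferred to the hydroxorhodium–diene complex and inserts the enal 1,4 with enantioface control (Hayashi–Miyaura conjugate addition), giving aldehyde 19 after hydrolysis of the oxa-π-allyl rhodium; on warming, the secondary benzylic trifluoroborate transmetalates with retention and the benzylrhodium adds to the tethered aldehyde faster than it undergoes β-hydride elimination, which is the known stereoretentive rhodium-catalysed 1,2-addition of secondary benzylic trifluoroborates to aldehydes, here run intramolecularly in relay with the conjugate addition. Ring B closes by a 6-exo-trig addition of C1 to the C2 carbonyl. C4 is set by the chiral diene ligand (catalyst control over the existing C11 centre), C1 is carried over unchanged from 5, and the C2 carbinol centre is left uncontrolled because steps 13 and 14 remove it. The step needs the aryl boron to react before the benzylic boron and 1,4-addition to win over 1,2-addition of the aryl group; the much faster transmetalation of the sp2 boron, the diene ligand and the temperature staging should secure both. The carbonate buffer traps the hydrogen fluoride released so that the silyl ethers survive.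

Step 13
Reactants: 20 (1S,4S)-4-[(2S,6S)-1,7-bis{[tert-butyl(dimethyl)silyl]oxy}-6-methylheptan-2-yl]-7,8-dimethoxy-1-methyl-1,2,3,4-tetrahydronaphthalen-2-ol
Product: 22 O-{(1S,4S)-4-[(2S,6S)-1,7-bis{[tert-butyl(dimethyl)silyl]oxy}-6-methylheptan-2-yl]-7,8-dimethoxy-1-methyl-1,2,3,4-tetrahydronaphthalen-2-yl} S-methyl carbonodithioate, via sodium xanthate 21 (not isolated)
Conditions: NaH, CS2, THF, 0 °C; then MeI, rt
Reagents that add atoms: carbon disulfide S=C=S; iodomethane CI
Why: Xanthate formation on the secondary C2 alkoxide should proceed without touching the neighbouring C1 and C4 centres and prepares the radical deoxygenation.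

Step 14
Reactants: 22 O-{(1S,4S)-4-[(2S,6S)-1,7-bis{[tert-butyl(dimethyl)silyl]oxy}-6-methylheptan-2-yl]-7,8-dimethoxy-1-methyl-1,2,3,4-tetrahydronaphthalen-2-yl} S-methyl carbonodithioate
Product: 23 (1R,4S)-4-[(2S,6S)-1,7-bis{[tert-butyl(dimethyl)silyl]oxy}-6-methylheptan-2-yl]-7,8-dimethoxy-1-methyl-1,2,3,4-tetrahydronaphthalene
Conditions: Bu3SnH, AIBN (cat.), toluene, 110 °C
Reagents that add atoms: none
Why: Barton–McCombie deoxygenation should turn C2 into a CH2 group through a secondary alkyl radical, so both C2 epimers converge on one compound while C1 and C4 are not involved.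

Step 15
Reactants: 23 (1R,4S)-4-[(2S,6S)-1,7-bis{[tert-butyl(dimethyl)silyl]oxy}-6-methylheptan-2-yl]-7,8-dimethoxy-1-methyl-1,2,3,4-tetrahydronaphthalene
Product: 25 (5R,8S)-8-[(2S,6S)-1,7-bis{[tert-butyl(dimethyl)silyl]oxy}-6-methylheptan-2-yl]-3,4-dimethoxy-5-methyl-5,6,7,8-tetrahydronaphthalene-2-carboxylic acid, via aryllithium 24 (not isolated)
Conditions: s-BuLi, TMEDA, THF, −78 °C; CO2; then dilute HCl, 0 °C
Reagents that add atoms: carbon dioxide O=C=O
Why: Directed ortho-metalation should lithiate C6, the only ring position ortho to a methoxy group, and carboxylation of the aryllithium then installs the acid regioselectively.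

Step 16
Reactants: 25 (5R,8S)-8-[(2S,6S)-1,7-bis{[tert-butyl(dimethyl)silyl]oxy}-6-methylheptan-2-yl]-3,4-dimethoxy-5-methyl-5,6,7,8-tetrahydronaphthalene-2-carboxylic acid
Product: 26 (5R,8S)-8-[(2S,6S)-1,7-dihydroxy-6-methylheptan-2-yl]-3,4-dihydroxy-5-methyl-5,6,7,8-tetrahydronaphthalene-2-carboxylic acid
Conditions: BBr3, CH2Cl2, −78 to 0 °C; then H2O
Reagents that add atoms: none
Why: BBr3 should cleave both aryl methyl ethers (bromide attack on the boron-complexed methyl groups) and both silyl ethers, and hydrolysis of the borates at or below 0 °C should free the catechol and the two primary alcohols without touching any stereocentre.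

Compound list
1 | 6-bromo-2,3-dimethoxybenzaldehyde | COc1ccc(Br)c(C=O)c1OC | starting material
2 | 1-bromo-2-ethenyl-3,4-dimethoxybenzene | COc1ccc(Br)c(C=C)c1OC | intermediate
3 | 2-[(1S)-1-(6-bromo-2,3-dimethoxyphenyl)ethyl]-4,4,5,5-tetramethyl-1,3,2-dioxaborolane | CC1(C)OB(OC1(C)C)[C@@H](C)c1c(Br)ccc(OC)c1OC | intermediate
4 | 2-{3,4-dimethoxy-2-[(1S)-1-(4,4,5,5-tetramethyl-1,3,2-dioxaborolan-2-yl)ethyl]phenyl}-4,4,5,5-tetramethyl-1,3,2-dioxaborolane | CC1(C)OB(OC1(C)C)[C@@H](C)c1c(B2OC(C)(C)C(C)(C)O2)ccc(OC)c1OC | intermediate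
5 | dipotassium trifluoro{(1S)-1-[2,3-dimethoxy-6-(trifluoroboranuidyl)phenyl]ethyl}boranuide | [K+].[K+].F[B-](F)(F)[C@@H](C)c1c([B-](F)(F)F)ccc(OC)c1OC | intermediate
6 | (2R)-3-bromo-2-methylpropan-1-ol | C[C@H](CO)CBr | starting material
7 | tert-butyl{[(2R)-3-bromo-2-methylpropyl]oxy}dimethylsilane | C[C@H](CO[Si](C)(C)C(C)(C)C)CBr | intermediate
8 | oxirane | C1CO1 | starting material
9 | [(2R)-3-{[tert-butyl(dimethyl)silyl]oxy}-2-methylpropyl]magnesium bromide | C[C@H](CO[Si](C)(C)C(C)(C)C)C[Mg]Br | intermediate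
10 | (4S)-5-{[tert-butyl(dimethyl)silyl]oxy}-4-methylpentan-1-ol | C[C@H](CO[Si](C)(C)C(C)(C)C)CCCO | intermediate
11 | tert-butyl{[(2S)-5-bromo-2-methylpentyl]oxy}dimethylsilane | C[C@H](CO[Si](C)(C)C(C)(C)C)CCCBr | intermediate
12 | methyl (2E)-4-bromobut-2-enoate | COC(=O)/C=C/CBr | starting material
13 | (2E)-4-bromobut-2-en-1-ol | OC/C=C/CBr | intermediate
14 | tert-butyl{[(2E)-4-bromobut-2-en-1-yl]oxy}dimethylsilane | CC(C)(C)[Si](C)(C)OC/C=C/CBr | intermediate
15 | [(4S)-5-{[tert-butyl(dimethyl)silyl]oxy}-4-methylpentyl]magnesium bromide | C[C@H](CO[Si](C)(C)C(C)(C)C)CCC[Mg]Br | intermediate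
16 | (2S,6S)-2-ethenyl-6-methylheptane-1,7-diol bis(tert-butyldimethylsilyl) ether | C[C@H](CO[Si](C)(C)C(C)(C)C)CCC[C@H](CO[Si](C)(C)C(C)(C)C)C=C | intermediate
17 | (2E)-but-2-enal | C/C=C/C=O | starting material
18 | (2E,4S,8S)-9-{[tert-butyl(dimethyl)silyl]oxy}-4-({[tert-butyl(dimethyl)silyl]oxy}methyl)-8-methylnon-2-enal | C[C@H](CO[Si](C)(C)C(C)(C)C)CCC[C@H](CO[Si](C)(C)C(C)(C)C)/C=C/C=O | intermediate
19 | potassium trifluoro[(1S)-1-{6-[(3S,4S,8S)-9-{[tert-butyl(dimethyl)silyl]oxy}-4-({[tert-butyl(dimethyl)silyl]oxy}methyl)-8-methyl-1-oxononan-3-yl]-2,3-dimethoxyphenyl}ethyl]boranuide | C[C@H](CO[Si](C)(C)C(C)(C)C)CCC[C@H](CO[Si](C)(C)C(C)(C)C)[C@H](CC=O)c1ccc(OC)c(OC)c1[C@H](C)[B-](F)(F)F.[K+] | intermediate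
20 | (1S,4S)-4-[(2S,6S)-1,7-bis{[tert-butyl(dimethyl)silyl]oxy}-6-methylheptan-2-yl]-7,8-dimethoxy-1-methyl-1,2,3,4-tetrahydronaphthalen-2-ol (both C2 epimers) | C[C@H](CO[Si](C)(C)C(C)(C)C)CCC[C@H](CO[Si](C)(C)C(C)(C)C)[C@@H]1CC(O)[C@@H](C)c2c1ccc(OC)c2OC | intermediate
21 | sodium O-{(1S,4S)-4-[(2S,6S)-1,7-bis{[tert-butyl(dimethyl)silyl]oxy}-6-methylheptan-2-yl]-7,8-dimethoxy-1-methyl-1,2,3,4-tetrahydronaphthalen-2-yl} carbonodithioate | C[C@H](CO[Si](C)(C)C(C)(C)C)CCC[C@H](CO[Si](C)(C)C(C)(C)C)[C@@H]1CC(OC(=S)[S-])[C@@H](C)c2c1ccc(OC)c2OC.[Na+] | intermediate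
22 | O-{(1S,4S)-4-[(2S,6S)-1,7-bis{[tert-butyl(dimethyl)silyl]oxy}-6-methylheptan-2-yl]-7,8-dimethoxy-1-methyl-1,2,3,4-tetrahydronaphthalen-2-yl} S-methyl carbonodithioate | C[C@H](CO[Si](C)(C)C(C)(C)C)CCC[C@H](CO[Si](C)(C)C(C)(C)C)[C@@H]1CC(OC(=S)SC)[C@@H](C)c2c1ccc(OC)c2OC | intermediate
23 | (1R,4S)-4-[(2S,6S)-1,7-bis{[tert-butyl(dimethyl)silyl]oxy}-6-methylheptan-2-yl]-7,8-dimethoxy-1-methyl-1,2,3,4-tetrahydronaphthalene | C[C@H](CO[Si](C)(C)C(C)(C)C)CCC[C@H](CO[Si](C)(C)C(C)(C)C)[C@@H]1CC[C@@H](C)c2c1ccc(OC)c2OC | intermediate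
24 | 6-lithio derivative of 23 (lithium on the aromatic carbon ortho to the C7 methoxy group) | C[C@H](CO[Si](C)(C)C(C)(C)C)CCC[C@H](CO[Si](C)(C)C(C)(C)C)[C@@H]1CC[C@@H](C)c2c1cc([Li])c(OC)c2OC | intermediate
25 | (5R,8S)-8-[(2S,6S)-1,7-bis{[tert-butyl(dimethyl)silyl]oxy}-6-methylheptan-2-yl]-3,4-dimethoxy-5-methyl-5,6,7,8-tetrahydronaphthalene-2-carboxylic acid | C[C@H](CO[Si](C)(C)C(C)(C)C)CCC[C@H](CO[Si](C)(C)C(C)(C)C)[C@@H]1CC[C@@H](C)c2c1cc(C(=O)O)c(OC)c2OC | intermediate
26 | (5R,8S)-8-[(2S,6S)-1,7-dihydroxy-6-methylheptan-2-yl]-3,4-dihydroxy-5-methyl-5,6,7,8-tetrahydronaphthalene-2-carboxylic acid | C[C@H](CO)CCC[C@H](CO)[C@@H]1CC[C@@H](C)c2c1cc(C(=O)O)c(O)c2O | target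

Total step count: 16. Longest linear sequence: 10 steps (from 6 through steps 5, 6, 7, 10, 11, 12, 13, 14, 15 and 16).

Steps most likely to fail

Step 12 (Proposed new method). The benzylic trifluoroborate may lose boron by protonation or the benzylrhodium may undergo β-hydride elimination before it adds to the unactivated aliphatic aldehyde, so that only the first bond forms; the aryl group may also add 1,2 to the enal. The fallback uses known chemistry, sets out from 2 and 18 and comes back at 23. Bromine–lithium exchange on 2 (n-BuLi, THF, −78 °C) and quenching with B(OiPr)3 should give (2-ethenyl-3,4-dimethoxyphenyl)boronic acid F1. Rhodium/chiral diene-catalysed 1,4-addition of F1 to 18 should give (3S,4S,8S)-9-{[tert-butyl(dimethyl)silyl]oxy}-4-({[tert-butyl(dimethyl)silyl]oxy}methyl)-3-(2-ethenyl-3,4-dimethoxyphenyl)-8-methylnonanal F2. NaBH4 reduction then gives the corresponding nonan-1-ol F3, and Appel bromination (CBr4, PPh3) gives the 1-bromononane F4. Copper hydride-catalysed enantioselective intramolecular hydroalkylation of the vinylarene (Cu(OAc)2, DTBM-SEGPHOS, (MeO)2MeSiH, LiOMe, THF) closes the C1–C2 bond, creates the methyl group and sets C1 under ligand control, giving 23 directly without the deoxygenation steps.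

Step 2. Hydrocupration of the vinyl group flanked by two ortho substituents may be slow, so that reduction of the alkene or low enantioselectivity takes over. The fallback sets the centre by hydrogenation instead; it sets out from 1 and comes back at 3. Ohira–Bestmann alkynylation of 1 should give 1-bromo-2-ethynyl-3,4-dimethoxybenzene F5. Copper/N-heterocyclic carbene-catalysed α-selective protoboration (B2pin2, MeOH) should give 2-[1-(6-bromo-2,3-dimethoxyphenyl)ethenyl]-4,4,5,5-tetramethyl-1,3,2-dioxaborolane F6. Rhodium/Walphos-catalysed asymmetric hydrogenation of this 1,1-disubstituted vinyl boronate then gives 3.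

Step 11. Cross-metathesis at the allylically branched alkene may stall through catalyst decomposition, or ruthenium hydride species may move the double bond and erode the C11 centre. The fallback builds the enal by olefination; it sets out from 16 and comes back at 18. Ozonolysis of 16 (O3, CH2Cl2, −78 °C; PPh3) should give (2R,6S)-7-{[tert-butyl(dimethyl)silyl]oxy}-2-({[tert-butyl(dimethyl)silyl]oxy}methyl)-6-methylheptanal F7, which is used at once to avoid epimerisation. Wittig reaction with (triphenylphosphoranylidene)acetaldehyde then gives 18.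

Further compounds
F1 | step 12 | (2-ethenyl-3,4-dimethoxyphenyl)boronic acid | COc1ccc(B(O)O)c(C=C)c1OC
F2 | step 12 | (3S,4S,8S)-9-{[tert-butyl(dimethyl)silyl]oxy}-4-({[tert-butyl(dimethyl)silyl]oxy}methyl)-3-(2-ethenyl-3,4-dimethoxyphenyl)-8-methylnonanal | C[C@H](CO[Si](C)(C)C(C)(C)C)CCC[C@H](CO[Si](C)(C)C(C)(C)C)[C@H](CC=O)c1ccc(OC)c(OC)c1C=C
F3 | step 12 | (3S,4S,8S)-9-{[tert-butyl(dimethyl)silyl]oxy}-4-({[tert-butyl(dimethyl)silyl]oxy}methyl)-3-(2-ethenyl-3,4-dimethoxyphenyl)-8-methylnonan-1-ol | C[C@H](CO[Si](C)(C)C(C)(C)C)CCC[C@H](CO[Si](C)(C)C(C)(C)C)[C@H](CCO)c1ccc(OC)c(OC)c1C=C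
F4 | step 12 | 1-[(3S,4S,8S)-1-bromo-9-{[tert-butyl(dimethyl)silyl]oxy}-4-({[tert-butyl(dimethyl)silyl]oxy}methyl)-8-methylnonan-3-yl]-2-ethenyl-3,4-dimethoxybenzene | C[C@H](CO[Si](C)(C)C(C)(C)C)CCC[C@H](CO[Si](C)(C)C(C)(C)C)[C@H](CCBr)c1ccc(OC)c(OC)c1C=C
F5 | step 2 | 1-bromo-2-ethynyl-3,4-dimethoxybenzene | COc1ccc(Br)c(C#C)c1OC
F6 | step 2 | 2-[1-(6-bromo-2,3-dimethoxyphenyl)ethenyl]-4,4,5,5-tetramethyl-1,3,2-dioxaborolane | C=C(B1OC(C)(C)C(C)(C)O1)c1c(Br)ccc(OC)c1OC
F7 | step 11 | (2R,6S)-7-{[tert-butyl(dimethyl)silyl]oxy}-2-({[tert-butyl(dimethyl)silyl]oxy}methyl)-6-methylheptanal | C[C@H](CO[Si](C)(C)C(C)(C)C)CCC[C@H](CO[Si](C)(C)C(C)(C)C)C=O
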